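**Strategy.** In the chromanone part (O1, C2–C4, C4a, C8a) the ether oxygen O1 on C8a stands para to the ester oxygen on C6, so ring B is a masked quinone. Coenzyme Q0 is alkynylated at the carbonyl that becomes C8a and converted into a spiro-dihydrofuran-3(2H)-one whose spiro carbon already carries O1 and the acyl carbon C4. In the key step acid induces a dienone–phenol rearrangement: C4 shifts from C8a to the neighbouring CH (C4a), which enlarges the five-membered oxacycle to the six-membered pyranone and aromatises ring B with O6–H free. O7-demethylation, SNAr with a fluorobenzaldehyde, carbonylative lactonisation and demethylation complete the depsidone.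

Key step: step 3

Remark on the chemistry: ring B is numbered as a chroman-4-one throughout. The target is achiral; the one stereocentre of 4, 5 and 6 is formed racemic and disappears in step 3. Compounds 1, 2 and 9 are taken as commercial.

**Step 1**
Reactants: 1 2,3-dimethoxy-5-methyl-1,4-benzoquinone (coenzyme Q0); 2 2-methylbut-3-yn-2-ol
Product: 4 rac-4-hydroxy-4-(3-hydroxy-3-methylbut-1-yn-1-yl)-2,3-dimethoxy-6-methylcyclohexa-2,5-dien-1-one, via dilithiated 2-methylbut-3-yn-2-ol 3 (not isolated)
Conditions: 2 (1.1 equiv), n-BuLi (2.2 equiv), THF, −78 → 0 °C; then 1, −78 °C; aq. NH4Cl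
Reagents that add atoms: none
Why: Alkynyllithium 1,2-addition to a quinone carbonyl; the acetylide end of 3 should add to C1 of 1, the carbonyl flanked by the unsubstituted C6–H and so less hindered than C4 next to the methyl group, giving the racemic p-quinol.

**Step 2**
Reactants: 4 rac-4-hydroxy-4-(3-hydroxy-3-methylbut-1-yn-1-yl)-2,3-dimethoxy-6-methylcyclohexa-2,5-dien-1-one
Product: 6 rac-6,7-dimethoxy-2,2,9-trimethyl-1-oxaspiro[4.5]deca-6,9-diene-4,8-dione, via hydroxy enone 5 (not isolated)
Conditions: Ph3PAuNTf2 (2 mol%), MeOH (1 equiv), toluene, rt; then CSA (0.2 equiv), CH2Cl2, rt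
Reagents that add atoms: none
Why: Meyer–Schuster rearrangement followed by acid-catalysed 5-endo oxa-Michael closure (the classical acetylenic 1,4-diol → dihydrofuran-3(2H)-one conversion); only the CMe2–OH should be transposed, because loss of the quinol hydroxyl would need cationic character on a carbon flanked by two electron-poor enone carbons, so the carbonyl appears next to the quinol carbon (5) and the protonated enone is then trapped by the quinol OH at its tertiary β-carbon.

**Step 3**
Reactants: 6 rac-6,7-dimethoxy-2,2,9-trimethyl-1-oxaspiro[4.5]deca-6,9-diene-4,8-dione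
Product: 7 6-hydroxy-7,8-dimethoxy-2,2,5-trimethylchroman-4-one
Conditions: TFA/CH2Cl2 (1:4), 0 °C → rt
Reagents that add atoms: none
Why: Dienone–phenol (quinol) rearrangement with 1,2-acyl shift, the closest known cases being acid-induced acyl migrations of 4-acylcyclohexa-2,5-dienones and ring-enlarging rearrangements of spiro[4.5]decadienones. Protonation of the cross-conjugated C8=O of 6 (a vinylogous ester, the most basic oxygen) makes C10–H electrophilic; the furanone carbonyl carbon C4 migrates from the spiro carbon C5 to C10, leaving a cation stabilised by the ring oxygen, and loss of the C10 proton aromatises the carbocycle. No ring is closed by a cyclisation: the six-membered pyranone is the former five-membered furanone enlarged by insertion of C10 (the future C4a) between the spiro carbon and C4, with the bonds O1–C8a, O1–C2, C2–C3 and C3–C4 carried over intact. No stereocentre is formed and the spiro centre disappears. The step needs migration of the acyl carbon and not of oxygen, secured because only the acyl shift leaves the cation on an oxygen-bearing carbon (an oxygen shift would leave an α-keto cation), and migration to C10 and not to the methoxy-bearing C6, secured because a shift to C6 is reversible and cannot end in aromatisation. The former dienone carbonyl should emerge as the free C6–OH needed later for the lactone.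

**Step 4**
Reactants: 7 6-hydroxy-7,8-dimethoxy-2,2,5-trimethylchroman-4-one
Product: 8 6,7-dihydroxy-8-methoxy-2,2,5-trimethylchroman-4-one
Conditions: BCl3 (2.5 equiv), CH2Cl2, −78 → 0 °C; H2O
Reagents that add atoms: none
Why: Chelation-directed Lewis-acid ether cleavage; the free C6–OH becomes an aryloxy–BCl2 that coordinates the neighbouring 7-OMe (also the methoxy para to the ketone), which should be cleaved to a cyclic catechol borate hydrolysed on work-up, while the 8-OMe with no adjacent OH survives and later distinguishes O8 from O6.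

**Step 5**
Reactants: 9 3-fluoro-5-methylanisole
Product: 11 2-fluoro-6-methoxy-4-methylbenzaldehyde, via aryllithium 10 (not isolated)
Conditions: n-BuLi (1.05 equiv), THF, −78 °C; DMF, −78 → 0 °C; aq. HCl
Reagents that add atoms: N,N-dimethylformamide CN(C)C=O
Why: Directed ortho-metalation; the C–H between F and OMe is the most acidic, so lithiation should occur there at −78 °C (cold enough to avoid benzyne formation) and DMF formylates 10.

**Step 6**
Reactants: 11 2-fluoro-6-methoxy-4-methylbenzaldehyde
Product: 12 3-bromo-2-fluoro-6-methoxy-4-methylbenzaldehyde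
Conditions: NBS (1.05 equiv), MeCN, rt
Reagents that add atoms: N-bromosuccinimide O=C1CCC(=O)N1Br
Why: Electrophilic aromatic bromination governed by the methoxy group; the position para to OMe (also ortho to CH3 and meta to CHO) should be attacked in preference to the ortho position, which is screened by the methoxy group turned away from the aldehyde.

**Step 7**
Reactants: 8 6,7-dihydroxy-8-methoxy-2,2,5-trimethylchroman-4-one; 12 3-bromo-2-fluoro-6-methoxy-4-methylbenzaldehyde
Product: 13 3-bromo-2-[(6-hydroxy-8-methoxy-2,2,5-trimethyl-4-oxochroman-7-yl)oxy]-6-methoxy-4-methylbenzaldehyde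
Conditions: K2CO3 (1.1 equiv), DMF, 70 °C, Ar
Reagents that add atoms: none
Why: SNAr (addition–elimination) on a 2-fluorobenzaldehyde; with one equivalent of base the more acidic 7-OH of 8 (para to the ketone) is ionised and should displace the fluoride activated by the ortho-formyl group, as in the selective 4-O-alkylation of 3,4-dihydroxyaryl ketones, while the bromide meta to CHO is not displaced.

**Step 8**
Reactants: 13 3-bromo-2-[(6-hydroxy-8-methoxy-2,2,5-trimethyl-4-oxochroman-7-yl)oxy]-6-methoxy-4-methylbenzaldehyde
Product: 14 di-O-methyl ether of the target (depsidone with OMe ortho to CHO on ring A and OMe at chromanone C8)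
Conditions: Pd(OAc)2 (5 mol%), Xantphos (7.5 mol%), CO (1 atm), K2CO3 (2 equiv), toluene, 100 °C
Reagents that add atoms: carbon monoxide [C-]#[O+]
Why: Palladium-catalysed carbonylative lactonisation (intramolecular aryloxycarbonylation); oxidative addition into C–Br, CO insertion and capture of the aroyl–palladium by the neighbouring C6 phenoxide should close the seven-membered depsidone lactone, the aldehyde and ketone being inert.

**Step 9**
Reactants: 14 di-O-methyl ether of the target
Product: 15 CNP0271978.0 (target depsidone)
Conditions: BBr3 (5 equiv), CH2Cl2, −78 → 0 °C; H2O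
Reagents that add atoms: none
Why: Lewis-acid cleavage of aryl methyl ethers with BBr3; the OMe ortho to the aldehyde (chelation) and the out-of-plane 8-OMe flanked by two oxygens should both be removed at low temperature, under which the aryl lactone, the diaryl ether and the 2,2-dimethylchromanone are expected to survive.

**Compound list**
1 | 2,3-dimethoxy-5-methyl-1,4-benzoquinone (coenzyme Q0) | CC1=CC(=O)C(OC)=C(OC)C1=O | starting material
2 | 2-methylbut-3-yn-2-ol | CC(C)(O)C#C | starting material
3 | dilithiated 2-methylbut-3-yn-2-ol (lithium alkoxide and lithium acetylide) | [Li]OC(C)(C)C#C[Li] | intermediate (not isolated)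
4 | rac-4-hydroxy-4-(3-hydroxy-3-methylbut-1-yn-1-yl)-2,3-dimethoxy-6-methylcyclohexa-2,5-dien-1-one | O=C1C(C)=CC(O)(C#CC(C)(C)O)C(OC)=C1OC | intermediate
5 | rac-4-hydroxy-2,3-dimethoxy-6-methyl-4-(3-methylbut-2-enoyl)cyclohexa-2,5-dien-1-one | O=C1C(C)=CC(O)(C(=O)C=C(C)C)C(OC)=C1OC | intermediate (not isolated)
6 | rac-6,7-dimethoxy-2,2,9-trimethyl-1-oxaspiro[4.5]deca-6,9-diene-4,8-dione | O=C1CC(C)(C)OC12C=C(C)C(=O)C(OC)=C2OC | intermediate
7 | 6-hydroxy-7,8-dimethoxy-2,2,5-trimethylchroman-4-one | O=C1CC(C)(C)Oc2c(OC)c(OC)c(O)c(C)c12 | intermediate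
8 | 6,7-dihydroxy-8-methoxy-2,2,5-trimethylchroman-4-one | O=C1CC(C)(C)Oc2c(OC)c(O)c(O)c(C)c12 | intermediate
9 | 3-fluoro-5-methylanisole | COc1cc(C)cc(F)c1 | starting material
10 | (2-fluoro-6-methoxy-4-methylphenyl)lithium | [Li]c1c(F)cc(C)cc1OC | intermediate (not isolated)
11 | 2-fluoro-6-methoxy-4-methylbenzaldehyde | O=Cc1c(F)cc(C)cc1OC | intermediate
12 | 3-bromo-2-fluoro-6-methoxy-4-methylbenzaldehyde | O=Cc1c(F)c(Br)c(C)cc1OC | intermediate
13 | 3-bromo-2-[(6-hydroxy-8-methoxy-2,2,5-trimethyl-4-oxochroman-7-yl)oxy]-6-methoxy-4-methylbenzaldehyde | O=C1CC(C)(C)Oc2c(OC)c(Oc3c(C=O)c(OC)cc(C)c3Br)c(O)c(C)c12 | intermediate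
14 | di-O-methyl ether of the target depsidone | Cc1cc(OC)c(C=O)c2c1C(=O)Oc1c(C)c3c(c(OC)c1O2)OC(C)(C)CC3=O | intermediate
15 | CNP0271978.0 (depsidone; ring A 3-formyl-4-hydroxy-6-methylbenzoyl, ring B 8-hydroxy-2,2,5-trimethylchroman-4-one esterified at O6 and etherified at O7) | Cc1cc(O)c(C=O)c2c1C(=O)Oc1c(C)c3c(c(O)c1O2)OC(C)(C)CC3=O | target

**Step count and risks**
Total: 9 steps. Longest linear sequence: 7 steps (1, 2, 3, 4, 7, 8, 9); the ring-A branch is steps 5 and 6.

Steps most likely to fail:

- **Step 3 (key step).** Instead of the 1,2-shift, the protonated dienone may lose the acyl group by C–C fragmentation to an aromatic hydroquinone ether, or the acyl group may settle on the methoxy-bearing carbon and block aromatisation. Fallback, setting out from 1 and returning at 7: 1 would be reduced with aqueous Na2S2O4 to 2,3-dimethoxy-5-methylbenzene-1,4-diol F1. F1 would then be heated with 3-methylbut-2-enoic acid in Eaton's reagent (P2O5/MeSO3H, 70 °C). Friedel–Crafts acylation at the only free ring position and oxa-Michael closure by the neighbouring hydroxyl should give 7. This contingency builds the pyranone ring directly, gives up the ring enlargement, and bypasses steps 1 and 2.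

- **Step 2.** The hydroxyl may be transposed in the wrong sense, the alkyne may simply be hydrated with the carbonyl next to CMe2, or the quinol may rearrange under acid before the ether ring has closed. Fallback, setting out from 1 and returning at 6: 1-ethoxyvinyllithium (ethyl vinyl ether, t-BuLi, THF, −78 °C) would be added to 1 to give 4-(1-ethoxyethenyl)-4-hydroxy-2,3-dimethoxy-6-methylcyclohexa-2,5-dien-1-one F2. Oxalic acid in wet THF would hydrolyse it to 4-acetyl-4-hydroxy-2,3-dimethoxy-6-methylcyclohexa-2,5-dien-1-one F3. The dianion of F3 (LDA, 2.2 equiv, THF, −78 °C) would be added to acetone to give 4-hydroxy-4-(3-hydroxy-3-methylbutanoyl)-2,3-dimethoxy-6-methylcyclohexa-2,5-dien-1-one F4. CSA in CH2Cl2 would dehydrate and cyclise F4 to 6. Here the carbonyl sits on the quinol carbon from the start.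

- **Step 7.** Arylation may occur at O6 instead of O7, substitution of the doubly ortho-substituted fluoride by the hindered phenoxide may be slow, and the catechol may be oxidised by air. Fallback, setting out from 7 and returning at 13: the C6–OH of 7 would be protected (MOMCl, i-Pr2NEt, CH2Cl2) as 7,8-dimethoxy-6-(methoxymethoxy)-2,2,5-trimethylchroman-4-one F5. NaSEt in DMF at 100 °C would remove the methyl para to the ketone to give 7-hydroxy-8-methoxy-6-(methoxymethoxy)-2,2,5-trimethylchroman-4-one F6. SNAr of F6 with 12 (Cs2CO3, DMSO, 80 °C) would give 3-bromo-6-methoxy-2-{[8-methoxy-6-(methoxymethoxy)-2,2,5-trimethyl-4-oxochroman-7-yl]oxy}-4-methylbenzaldehyde F7. HCl in MeOH would remove the MOM group to give 13. Only one phenol is free during the arylation.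

**Further compounds**
F1 | step 3 | 2,3-dimethoxy-5-methylbenzene-1,4-diol | Cc1cc(O)c(OC)c(OC)c1O
F2 | step 2 | rac-4-(1-ethoxyethenyl)-4-hydroxy-2,3-dimethoxy-6-methylcyclohexa-2,5-dien-1-one | O=C1C(C)=CC(O)(C(=C)OCC)C(OC)=C1OC
F3 | step 2 | rac-4-acetyl-4-hydroxy-2,3-dimethoxy-6-methylcyclohexa-2,5-dien-1-one | O=C1C(C)=CC(O)(C(C)=O)C(OC)=C1OC
F4 | step 2 | rac-4-hydroxy-4-(3-hydroxy-3-methylbutanoyl)-2,3-dimethoxy-6-methylcyclohexa-2,5-dien-1-one | O=C1C(C)=CC(O)(C(=O)CC(C)(C)O)C(OC)=C1OC
F5 | step 7 | 7,8-dimethoxy-6-(methoxymethoxy)-2,2,5-trimethylchroman-4-one | O=C1CC(C)(C)Oc2c(OC)c(OC)c(OCOC)c(C)c12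
F6 | step 7 | 7-hydroxy-8-methoxy-6-(methoxymethoxy)-2,2,5-trimethylchroman-4-one | O=C1CC(C)(C)Oc2c(OC)c(O)c(OCOC)c(C)c12
F7 | step 7 | 3-bromo-6-methoxy-2-{[8-methoxy-6-(methoxymethoxy)-2,2,5-trimethyl-4-oxochroman-7-yl]oxy}-4-methylbenzaldehyde | O=C1CC(C)(C)Oc2c(OC)c(Oc3c(C=O)c(OC)cc(C)c3Br)c(OCOC)c(C)c12
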